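All runs are calculated on assumed constants.

You read Tuesday's and Saturday's at 1.0 h, so count how many midpoint times fit into that reading time. The midpoint time is the time at which starting material reads about 50% of the charge.

| flask | starting material | other conformer | precatalyst | added ligand | temperature | remark | time |
|---|---|---|---|---|---|---|---|
| theta | 2.1 M | 0.10 equiv | 10 mol% | 80 mM | 29 °C | run made earlier |  |
| alpha | 2.1 M | 0.10 equiv | 10 mol% | 80 mM | 37 °C | run made earlier |  |
| Tuesday's | 1.5 M | 0.100 equiv | 10 mol% | 80 mM | 25 °C |  | 1.0 h |
| Saturday's | 1.5 M | 0.100 equiv | 10 mol% | 80 mM | 40 °C |  | 1.0 h |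

| run | time / min | other conformer / % | isomer of the product / % | starting material / % | target / % |
|---|---|---|---|---|---|
| theta | 4.00 | 0 | 1 | 81 | 16 |
| theta | 8.00 | 0 | 2 | 48 | 47 |
| theta | 20.0 | 0 | 1 | 5 | 92 |
| theta | 50.0 | 0 | 5 | 0 | 93 |
| alpha | 2.00 | 2 | 0 | 78 | 23 |
| alpha | 4.00 | 2 | 4 | 50 | 51 |
| alpha | 12.0 | 0 | 2 | 5 | 94 |
| alpha | 30.0 | 0 | 4 | 1 | 98 |

(scatter of a reading: 2 percentage points)

- which of these there is most of at the end, counted by the starting material in it, Tuesday's (starting material / other conformer / isomer of the product / target)
- which of these there is most of at the end, counted by the starting material in it, Saturday's (starting material / other conformer / isomer of the product / target)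
- final amount of the leader among these, as a percentage of the starting material and other conformer together charged, in Tuesday's
- final amount of the leader among these, as a percentage of the starting material and other conformer together charged, in Saturday's

1. Fastest rung: the other conformer. The theta run reads 0% of it at 4.00 min, and isomer of the product reads 5% at 50.0 min, out of the 9.09% charged as other conformer, so in that reading part of the other conformer ends as isomer of the product and the rest seems to return to starting material.

2. Next rung: the induction period. In the theta run, target gains 16% in the first 4.00 min and more in the next interval, 31 percentage points. This reads as precatalyst still turning into catalyst.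

3. Next rung: the midpoint time. It reads 8.00 min in the theta run and 4.00 min in the alpha run, a factor of 2.00 between 29 °C and 37 °C. Carried down to 25 °C, that factor gives 11.3 min.

Now put that answer back in. It belongs to 210 mM of precatalyst, but Tuesday's flask holds 150 mM. Taking rate as proportional to catalyst, which is a guess because no earlier run varies that charge, gives 15.8 min. The same reckoning gives 4.32 min for Saturday's flask.

4. Slowest rung: the reading time. The theta run reads 92% target at 2.50 midpoint times, and the alpha run reads 94% at 3.00. Tuesday's flask is read later, at 3.79 midpoint times, and Saturday's at 13.9. My reckoning therefore puts target ahead in both flasks, at about those readings or above.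

The forecast gives target at 93% (84% to 97%) for Tuesday's and target at 95% (91% to 98%) for Saturday's, from “roughly first-order loss of starting material”.

The flasks give target at 94.1% in Tuesday's and target at 96.4% in Saturday's.

    catalyst + added ligand ⇌ idle complex (K = 4.10 L mol⁻¹, k = 0.00590 L mol⁻¹ s⁻¹, Ea = 71.0 kJ mol⁻¹, ΔH = −15.0 kJ mol⁻¹)
    starting material ⇌ other conformer (K = 0.00700, k = 1.70 × 10⁻⁴ s⁻¹, Ea = 94.0 kJ mol⁻¹, ΔH = −37.0 kJ mol⁻¹)
    starting material + catalyst → catalyst + target (k = 0.0240 L mol⁻¹ s⁻¹, Ea = 51.0 kJ mol⁻¹)
    precatalyst ⇌ catalyst (K = 3.30, k = 7.50 × 10⁻⁴ s⁻¹, Ea = 98.0 kJ mol⁻¹, ΔH = −36.0 kJ mol⁻¹)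
    catalyst + other conformer → catalyst + isomer of the product (k = 0.310 L mol⁻¹ s⁻¹, Ea = 49.0 kJ mol⁻¹)
    (constants at 25 °C)

In Tuesday's flask, the middle of the turnover to target falls at 13.9 min, against the reckoned 15.8 min. The largest single effect on Tuesday's target is the backward run from other conformer to starting material: with that run taken away, Tuesday's flask ends at 77.3% target instead of 94.1%, and Saturday's flask at 69.2% instead of 96.4%. To put Tuesday's number in doubt, a run must move it: target has shifted by 6 points at a reading time of 0.545 h, or at 4.5 mol% of precatalyst.

Tuesday's flask read at 15 min stands at 0.949 midpoint times, so starting material should read close to the theta run's 48%. That flask gives 44.7% starting material and 51.5% target.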